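I follow the electrophile left and not the target, because the green run's target reading falls from 19.0 % to 8.7 % while electrophile is still reacting.

| flask | electrophile | nucleophile | free base | remark | time |
|---|---|---|---|---|---|
| green | 0.10 M (fed, over 4.0 min) | 1.2 equiv | 1 equiv | run made earlier; the fed solution adds 0.50 times the starting volume |  |
| teal | 0.10 M (fed, over 4.0 min) | 1.2 equiv | 2.6 equiv | run made earlier; the fed solution adds 0.50 times the starting volume |  |
| Wednesday's | 0.10 M (fed, over 4.0 min) | 1.20 equiv | 0.800 equiv | the fed solution adds 0.50 times the starting volume | 40 min |
| Tuesday's | 0.10 M (fed, over 4.0 min) | 1.20 equiv | 1.20 equiv | the fed solution adds 0.50 times the starting volume | 40 min |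
| Saturday's | 0.10 M (fed, over 4.0 min) | 1.20 equiv | 1.80 equiv | the fed solution adds 0.50 times the starting volume | 40 min |

| run | time / min | electrophile / % | target / % |
|---|---|---|---|
| green | 2.50 | 54.7 | 7.4 |
| green | 5.00 | 76.2 | 16.3 |
| green | 12.0 | 47.9 | 19.0 |
| green | 30.0 | 22.8 | 8.7 |
| teal | 4.00 | 83.1 | 13.0 |
| teal | 10.0 | 53.5 | 19.3 |
| teal | 20.0 | 33.3 | 13.0 |
| teal | 30.0 | 23.0 | 9.0 |

(scatter of a reading: 0.5 percentage points)

- charges are per starting volume, the dose included; the dosed solution carries all of it
- on the list of suspects stand: target <-> isomer of the product; acid set free + free base <-> salt of the base; electrophile + nucleophile -> acid set free + target; nucleophile + acid set free <-> protonated nucleophile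
- percentages count the whole charge, also what has not yet gone in

- part of the electrophile that has reacted at the end, Wednesday's
- part of the electrophile that has reacted at the end, Tuesday's
- part of the electrophile that has reacted at the end, Saturday's
- what raising the equivalents of free base from its lowest to its highest value here does to the part of the electrophile that has reacted (changes below 5 percentage points count as none) (it falls / no change / it rises)

At 30.0 min green holds 22.8 % of electrophile and teal 23.0 %, despite 1 equiv against 2.6 equiv of free base, so I expect Tuesday's and Saturday's, which lie between them, to follow that curve.

The electrophile is the limiting reagent. With x its fraction left and 0.200 the excess of nucleophile, I use L = ln(c(nucleophile)/c(electrophile)) = ln((x + excess)/x), which for a second-order step climbs in a straight line after the feed. Green gives 0.349 at 12.0 min and 0.630 at 30.0 min, hence 0.0156 /min. This is the climb, the rise of L per minute. At 40 min L stands at 0.786, so x is 16.7 % and I reckon 83.3 % reacted in Tuesday's and Saturday's flasks.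

In Wednesday's flask the acid set free overtakes the 0.800 equiv of free base once x reaches 20.0 %, which the climb puts at 34.1 min, earlier than the end by 5.90 min.

The forecast gives 82.8 % for Wednesday's, 83.2 % for Tuesday's, 83.2 % for Saturday's and the trend no change; of Wednesday's ending it says “Over the last 6 min this barely matters”.

The flasks give 82.4 %, 83.3 % and 83.4 %, so the trend is no change: 0.99 percentage points against a margin of 5 points.

    target ⇌ isomer of the product (K = 18.0, k = 0.00330 /s)
    acid set free + free base ⇌ salt of the base, settled at all times (K = 7.10 × 10⁵ /M)
    electrophile + nucleophile → acid set free + target (k = 0.0200 /M/s)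
    nucleophile + acid set free ⇌ protonated nucleophile, settled at all times (K = 6900 /M)

At the end of Wednesday's flask the isomer of the product stands at 75.4 % against 7.02 % of target. In Wednesday's flask at 8.76 min the target's forward half-life to the isomer is 3.5 min, shorter than the electrophile's 11 min in the coupling.

For the neighbour of Wednesday's flask with 0.060 M of electrophile, equivalents held, the climb scales with concentration to 0.00936 /min. Green's line runs back to the charged value 0.182 at 1.32 min, so L reaches 0.544 at 40 min, which means 72.4 % reacted; the computed flask gives 72.1 %.

The runs were generated by integration with made-up constants; the scatter is artificial.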